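**One-step world.** In a one-step world starting material simply becomes target, and the question for the flask is how far the enzyme gets in the time given.

- north-east: starting material 0.18 M (fed, over 30 s); enzyme 91 µM; run made earlier; the fed solution adds 0.25 times the starting volume
- flask: starting material 0.091 M (fed, over 30 s); enzyme 91 µM; time 4.0 min; the fed solution adds 0.25 times the starting volume

north-east run (percent of the starting material charged)

| time / s | target / % | complex / % | starting material / % |
|---|---|---|---|
| 10.0 | 7 | 1 | 27 |
| 20.0 | 17 | 1 | 50 |
| 30.0 | 28 | 2 | 72 |
| 40.0 | 37 | 0 | 64 |
| 50.0 | 49 | 0 | 51 |

(readings scatter by 1.5 percentage points)

1. the species in which most of what was charged as starting material, at 4.0 min sits (target / complex / starting material)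
2. the largest share itself, whichever of these holds it, in percent of the starting material charged

- amounts are per litre of the starting volume; all of the dose is in the solution fed
- the numbers in the tables scatter with a standard deviation of 1.5 percentage points
- percentages count the whole charge, also what has not yet gone in

**Enzyme balance.** I write the balance of the reagent charged in the smaller amount. In the flask the enzyme is 0.100 % of the charge, so the complex can hold no more than that, and to convert the whole charge each enzyme must turn over 1000 times. The north-east reading of 49 % target at 50.0 s gives, as a reading with its scatter, an average turnover frequency of 19.4 /s. Over the flask's 4.0 min that pace offers 4.65 times the need, my turnover margin: turnovers on offer over turnovers required.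

**Two extremes.** If the enzyme keeps this pace throughout, the flask clears at 51.6 s and target holds the full charge. If the enzyme stopped when the feed ended, at 30 s, target would stand at 58.2 %, still ahead of starting material. I place the flask between them, towards the upper one: target in the north-east run still gained 12 percentage points between 40.0 s and 50.0 s.

**The forecast.** The forecast says target at 99.5 %, within 95 % to 100 %: “By 240 s essentially everything should be target”. That number is what a straight line through the last two north-east readings of target gives, cut at the full charge. My own range runs from 58.2 % to the full charge, wider than the forecast's.

**The flask.** The flask holds target at 89.7 % at 4.00 min, and 90.2 % at 40.0 min.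

    starting material + enzyme ⇌ complex (K = 23.0 /M, k = 4000 /M/s)
    complex ⇌ enzyme + target (K = 0.400 M, k = 44.0 /s)
    2 enzyme → spent catalyst (k = 130 /M/s)

Of the 4656 turnovers per enzyme charged that the margin of 4.65 offered, the flask made 897 net. The neighbour charged with 2.3 × 10⁻⁵ M of enzyme has a margin of 1.18, and it holds 76.0 % target at 4.00 min.

The runs are simulated with made-up constants.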